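All runs were computed for an exercise, noise included.

Target and starting material together stay at what you charged: the birch flask's readings sum to 102 % at 120 min and 101 % at 480 min, with a scatter of 1 percentage point on each reading. So you can follow this flask by one amount, and the question is why it stops.

| setting | birch | flask |
|---|---|---|
| starting material | 0.10 M | 0.10 M |
| free enzyme | 81 µM | 81 µM |
| temperature | 37 °C | 37 °C |
| remark | the very flask that is asked about, followed so far |  |
| time |  | 12 h |

- birch (time / min: target / %, starting material / %): 120: 71.1, 31.0; 240: 75.9, 21.9; 300: 79.0, 20.2; 480: 81.6, 19.4

(scatter of a reading: 1 percentage point)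

- epsilon: at 12 h add free enzyme, 100 % of the amount charged, then wait 4.0 h
- eta: at 12 h add starting material, 50.0 % of the amount charged, then wait 4.0 h
- alpha: change nothing and wait 4.0 h more
- gamma: at 12 h raise the temperature by 10 K, then wait 4.0 h

- what is added takes up no volume worth counting
- a reading or a percentage of target counts all its forms, free or not
- the earlier runs do not show what temperature does; that part of a forecast is a guess

* target, in percent of the starting material first charged, at 12 h
* the option that brings most further target ("none" if no option brings more than 2 percentage points) (epsilon / eta / alpha / gamma / none)
* target present, in percent of the starting material first charged, after eta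
* target present, in percent of the starting material first charged, after alpha

Build it up. Start with the main step by itself, starting material to target at a steady first-order pace, taken from the first reading:

pace = ln(charged / left) / time = 0.586 h⁻¹

That pace leaves 0.921 % at 480 min, but the reading is 19.4 %, far more, so something stops the step.

Now add an enzyme that dies. The birch flask then ends when its enzyme has done its work:

target made / enzyme charged = 81.6 % × 0.10 M / 81 µM = 1010

Call this the turnover count (the turnover number), read off that one scattered reading: the target one enzyme makes on average before it stops.

Then add a reverse step. It gives the same plateau with the enzyme still alive, and these readings do not separate the two. My own bet, a judgement, is the dying enzyme. On that view target at 12 h stands near 81.6 %, and waiting or adding starting material brings little. A fresh charge brings a fresh count: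

1010 × 81 µM = 81.6 mM, against 19.4 mM of starting material left

Because the fresh count is larger than what is left, I name epsilon.

The forecast differs from my reckoning: “I lean towards equilibrium, which is a judgement call.” It gives 81.8 % now, eta as best, 120 % after eta and 81.9 % after alpha.

The flask gives 81.7 % now, and epsilon is best with a gain of 18 points. Eta ends at 82.1 % and alpha at 81.9 %. The forecast and the flask part on eta: at 720 min the flask holds 0.0499 % of its catalyst in a form that can turn over.

    free enzyme → spent catalyst B (k = 7.00 × 10⁻⁵ s⁻¹, Ea = 99.0 kJ mol⁻¹)
    free enzyme → unfolded enzyme (k = 1.60 × 10⁻⁵ s⁻¹, Ea = 210 kJ mol⁻¹)
    crystals ⇌ target, rate k3*(cs3 - [target]) while solid is left; crystals form when [target] > cs3 (solubility = 48.0 mM, k = 0.00610 s⁻¹)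
    starting material + free enzyme → target + free enzyme, rate k4*[starting material]*[free enzyme]/(1 + ([starting material]/Km4)) (16.0 mM, k = 91.0 M⁻¹ s⁻¹, Ea = 52.0 kJ mol⁻¹)
    2 free enzyme → spent catalyst A (k = 26.0 M⁻¹ s⁻¹, Ea = 36.0 kJ mol⁻¹)
    (constants at 37 °C)

Epsilon's gain of 18 points stood against 18.3 % of starting material still free at 720 min. For the neighbour flask charged with 0.40 M of starting material and the same charge of free enzyme, the count of 1010 gives 20.5 % of target; at 12 h that neighbour flask had made 26.0 %, a count of 1284. Left untouched, the birch flask has come to rest to within 0.30 points: target goes from 81.7 % at 12 h to 82.0 % at 7200 min, when free enzyme is 0 % and starting material stands at 18.0 %.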